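## Structural features

The target is a flavanone: benzo ring A is fused through C4a and C8a to the dihydropyranone ring C (O1, C2, C3, C4=O), and the 3,4-dimethoxyphenyl ring B sits on C2. Ring A has hydrogen at C5 and a free hydroxyl at C7 flanked by two 3-methylbut-2-enyl (prenyl) chains at C6 and C8. C2 is the only stereocentre and is S; it is benzylic, bonded to O1 and beta to the C4 carbonyl, so it has no stereochemical neighbour to relay from. That position is configurationally fragile, because base opens ring C by retro-oxa-Michael elimination and re-closure gives the racemate. The prenyl alkenes are the second fragile feature: they do not tolerate hydrogenation or electrophilic halogen, and under acid each can cyclise onto the C7 hydroxyl. The real difficulty is one of order: two linear prenyl groups must be placed ortho to a phenol and C2 must be set as a single enantiomer, with no strong base or acid afterwards. The plan exploits the fact that the C4 carbonyl is the only atom between C4a of ring A and the C3–C2 unit bearing ring B, while O1 sits on C8a ortho to C4a. Ring C is therefore the sum of an ortho-iodophenol, carbon monoxide and an aryl alkyne, and the flat chromen-4-one so formed can carry all the ring A chemistry before C2 becomes stereogenic.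

## Logic of the disconnections

**13 back to 10.** The C2–H and C3–H bonds are cut, that is, H2 is removed across C2–C3. This is the last forward step because the iodination and the basic coupling that ring A needs would endanger a C2 stereocentre, whereas 10 is flat and cannot racemise. The gain is the loss of the only stereocentre and of all base sensitivity in the intermediates. The forward step must deliver hydride to C2 on one face under catalyst control in a non-basic medium, leave the C4 carbonyl and the two trisubstituted alkenes untouched, and cope with the free hydroxyl of 10.

**10 back to 8 and 9.** The C6–CH2 and C8–CH2 bonds are cut. Cutting here turns both side chains into one purchasable five-carbon reagent used twice and leaves a symmetrical pair of aryl–halogen handles. The forward coupling must join each aryl carbon to the primary terminus of the allyl unit of 9, not the tertiary one, at two hindered positions beside an ionisable hydroxyl.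

**8 back to 7.** The C6–I and C8–I bonds are cut. These are the two positions ortho to the C7 hydroxyl (its para position is the ring fusion carbon C4a), so the hydroxyl of 7 directs both halogens and no directing group has to be added. The forward step must halogenate ring A twice and leave ring B and C3 alone, which calls for a reagent that reacts only with phenols under buffered conditions.

**7 back to 2, 3 and 4.** Three bonds are cut: C4–C4a, C3–C4 and O1–C2. This removes ring C entirely and divides the skeleton into a ring A piece (2), a one-carbon piece (3) and a ring B piece (4) that already holds C2 and C3. It is the largest gain in simplicity in the route. The forward step must insert 3 before the alkyne couples, and must close the ring through oxygen onto the alkyne carbon remote from the carbonyl (six-membered), not the near one (five-membered).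

**2 back to 1.** The two O–acetyl bonds are cut. Compound 1 carries two free hydroxyls, is electron-rich and sensitive to air and light, and would enter the key step as a phenoxide. Masking both oxygens as esters that the amine of the key step removes in the flask costs one simple step and no separate deprotection. Compounds 1, 3, 4 and 9 are purchased.

## Other disconnections considered

**Alternative 1:** The cut removes three ring A bonds, C4a–C8a, C5–C6 and C7–C8, the first of which also belongs to ring C. In the forward direction the tethered diyne A1 (a terminal ynone joined through C3, C2 and O1 to a prenyl-substituted ynol ether) and the silyloxyalkyne A2 would undergo a [2+2+2] cyclotrimerisation on a cationic rhodium catalyst such as [Rh(cod)2]BF4/BINAP to give A3, and fluoride would then release 13.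
- In its favour: ring A is made with all four substituents in place, so there is no electrophilic substitution and no allyl–metal regiochemistry, and C2 is introduced early and never sees base.
- Against it: A1 is an alkynyl ether of a secondary benzylic alcohol and a beta-alkoxy ynone at once. Thermal sigmatropic or retro-ene fragmentation of the ynol ether and E1cB loss of the oxygen substituent are both plausible before any cyclisation.
- Against it: the orientation in which A2 inserts (silyloxy carbon next to C8 or next to C5) is not fixed by the tether, and the 1,4-enyne units offer rhodium competing ene pathways.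
- Structure: the alternative is the better plan for the substitution pattern of ring A, which it builds instead of decorating.
- Mechanism: it forms three C–C bonds and two rings in one step against three bonds and one ring, which is also better, but it has a regiochemical question that the chosen key step does not have.
- Step economy: A1 and A2 each need several steps, one of them asymmetric, so the longest line would clearly exceed the five steps of the chosen route. On stereocentres formed in the key step the two plans are equal (none).

**Alternative 2:** The cut is the single bond C4–C4a. In the forward direction the bromoaryl ether A4, which already carries C2 in the S configuration and a Weinreb amide at C4, would undergo bromine–lithium exchange at low temperature, and the aryllithium would attack the amide carbonyl to close ring C as A5.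
- In its favour: a Parham cyclisation onto a Weinreb amide is reliable for six-membered rings, and the chelated tetrahedral intermediate stops over-addition.
- In its favour: no toxic gas is used, and the absolute configuration would come from a benzylic alcohol precursor of known configuration. On predictability of configuration this is better than the chosen plan, which relies on a late catalytic step.
- Against it: the alpha hydrogens of the beta-aryloxy amide are acidic, and deprotonation in place of halogen exchange would eject the phenoxide and destroy C2.
- Against it, and more seriously: A5 has no prenyl groups. Desilylation, double halogenation and a basic cross-coupling would then have to be run on a flavanone that racemises by ring opening, or the prenyl groups would have to be carried on a hexasubstituted bromoarene through the lithiation.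
- Structure: the chosen plan is superior, because it does the ring A chemistry on a flat intermediate.
- Mechanism: the alternative forms one bond against three.
- Step economy: building A4, cyclising and then functionalising ring A would need about twice as many steps. The need for cryogenic organolithium chemistry is roughly an equal operational burden to handling carbon monoxide.

**Alternative 3:** The cut removes C4–C4a, C5–C6, C7–C8, C4a–C8a and O1–C2 at once. In the forward direction the cinnamic acid A6 and three units of malonic acid A7, after activation as thioesters by ligases, would be condensed by a chalcone synthase acting with a chalcone reductase, and a chalcone isomerase would close ring C to give A8.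
- In its favour: five bonds, two rings and the S configuration at C2 arise in one aqueous operation without protecting groups. On bond economy and on intrinsic stereocontrol at C2 this is better than the chosen plan.
- Against it: the starter lacks the 4-hydroxyl that the ligase and synthase normally recognise. Synthase–reductase coupling is seldom complete, so 5-hydroxy congeners would accompany A8, and only isomerases that accept 6'-deoxychalcones would close the ring.
- Against it, decisively: A8 still lacks both prenyl groups. Chemical prenylation of A8 meets the same racemisation problem as alternative 2, and enzymatic prenylation needs two transferases of different regioselectivity whose acceptance of this substrate is unknown.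
- Structure and mechanism: the enzymatic cascade is the more elegant construction of rings A and C.
- Step economy: it is nominally shorter to A8, but the distance from A8 to 13 and the enzyme development make the chosen plan the more predictable one.

Key step: step 2

Assumption: (S)-DTBM-SEGPHOS is taken as the ligand antipode whose copper hydride adds to the C2 face leading to the (2S) product; the sense has to be confirmed in the first run, and the (R)-ligand is used without other change if it proves to be the reverse.

## Route

Step 1
Reactants: 1 4-iodoresorcinol (4-iodobenzene-1,3-diol)
Product: 2 4-iodo-1,3-phenylene diacetate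
Conditions: Ac2O, pyridine, DMAP (cat.), CH2Cl2, 0 °C to rt
Reagents that add atoms: acetic anhydride, CC(=O)OC(C)=O
Why: DMAP-catalysed O-acetylation of both phenols (nucleophilic acyl substitution); the diacetate is bench-stable, is not a phenoxide at the oxidative addition stage, and is unmasked by the amine of the next step, so no deprotection step is added.

Step 2
Reactants: 2 4-iodo-1,3-phenylene diacetate; 3 carbon monoxide; 4 4-ethynyl-1,2-dimethoxybenzene
Product: 7 2-(3,4-dimethoxyphenyl)-7-hydroxychromen-4-one, via ynone diacetate 5 (not isolated), via diethylamino enone 6 (not isolated)
Conditions: PdCl2(PPh3)2 (5 mol %), dppp (5 mol %), thiourea (5 mol %), Et2NH–DBU, CO (1 atm, balloon), 40 °C then 60 °C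
Reagents that add atoms: none
Why: This is the palladium-catalysed carbonylative Sonogashira coupling and cyclisation of ortho-iodophenol acetates, carbon monoxide and aryl acetylenes, the closest known reaction type and one established for flavones. PdCl2(PPh3)2 is reduced in the flask to zerovalent palladium, which inserts into the C4a–I bond of 2; insertion of 3 gives the aroyl palladium iodide (C4–C4a), and amine-assisted transfer of the alkynyl group of 4 followed by reductive elimination forms C3–C4 and releases ynone 5. Diethylamine then cleaves both aryl acetates and adds to the beta carbon of the ynone to give enaminone 6. The freed ortho hydroxyl attacks that same carbon and expels the amine, forming O1–C2 and closing ring C in the 6-endo mode (6-endo-dig with respect to the ynone, carried out as a 6-endo-trig addition–elimination on 6). No stereocentre is formed and the product is flat. Three selectivities are needed: carbonylative over direct coupling, secured by the copper-free conditions, the CO atmosphere and the electron-rich aryl palladium, which inserts CO quickly; 6-endo over 5-exo closure, secured by the secondary amine, which occupies the beta carbon before oxygen can attack the alpha carbon; and the site of acylation on ring A, fixed by the single C–I bond. The acetates keep the iodoarene less electron-rich during oxidative addition and release the phenols only once the amine is present, and balloon pressure suffices, so no pressure vessel is needed.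

Step 3
Reactants: 7 2-(3,4-dimethoxyphenyl)-7-hydroxychromen-4-one
Product: 8 2-(3,4-dimethoxyphenyl)-7-hydroxy-6,8-diiodochromen-4-one
Conditions: BnMe3N·ICl2 (2.2 equiv), NaHCO3, CH2Cl2–MeOH, rt, dark
Reagents that add atoms: benzyltrimethylammonium dichloroiodate, C[N+](C)(C)Cc1ccccc1.Cl[I-]Cl
Why: Electrophilic ortho,ortho'-diiodination of a para-substituted phenol; under bicarbonate buffering the ammonium dichloroiodate reacts only with the phenol ring, so C8 and then C6 are iodinated while the dimethoxyphenyl ring B and C3 stay untouched, and no ammonia–iodine mixture is needed.

Step 4
Reactants: 8 2-(3,4-dimethoxyphenyl)-7-hydroxy-6,8-diiodochromen-4-one; 9 prenylboronic acid pinacol ester (4,4,5,5-tetramethyl-2-(3-methylbut-2-enyl)-1,3,2-dioxaborolane, 3 equiv)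
Product: 10 2-(3,4-dimethoxyphenyl)-7-hydroxy-6,8-bis(3-methylbut-2-enyl)chromen-4-one
Conditions: Pd(OAc)2 (5 mol %), tBuXPhos (10 mol %), K3PO4, MeCN–H2O, 70 °C
Reagents that add atoms: none
Why: Double Suzuki–Miyaura coupling of an aryl iodide with a 3,3-disubstituted allylboronate; a bulky di-tert-butylbiarylphosphine is chosen because such ligands steer reductive elimination to the unhindered primary allyl terminus and so give the linear prenyl arene. The flat chromen-4-one and its phenoxide tolerate aqueous phosphate, and boron replaces tin for safety.

Step 5
Reactants: 10 2-(3,4-dimethoxyphenyl)-7-hydroxy-6,8-bis(3-methylbut-2-enyl)chromen-4-one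
Product: 13 (2S)-2-(3,4-dimethoxyphenyl)-7-hydroxy-6,8-bis(3-methylbut-2-enyl)chroman-4-one, via aryl silyl ether 11 (not isolated), via bis-silyl enol ether 12 (not isolated)
Conditions: Cu(OAc)2 (5 mol %), (S)-DTBM-SEGPHOS (5.5 mol %), (EtO)2MeSiH (4 equiv), THF, 0 °C to rt; then aq. NH4F, 0 °C
Reagents that add atoms: none
Why: Copper hydride asymmetric conjugate reduction of a chromen-4-one: the phenol is first silylated by the silane with loss of H2 (11), the ligated copper hydride adds hydride to C2 on the face selected by the chiral bisphosphine (catalyst control of the C2 stereocentre), and the copper enolate is trapped by the silane as silyl enol ether 12. Mild fluoride hydrolysis then returns the ketone and the phenol without base or strong acid, so C2 is not scrambled and the prenyl groups do not cyclise; unactivated trisubstituted alkenes are inert to copper hydride.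

## Compound list

1 | 4-iodoresorcinol (4-iodobenzene-1,3-diol) | Oc1ccc(I)c(O)c1 | starting material
2 | 4-iodo-1,3-phenylene diacetate | CC(=O)Oc1ccc(I)c(OC(C)=O)c1 | intermediate
3 | carbon monoxide | [C-]#[O+] | starting material
4 | 4-ethynyl-1,2-dimethoxybenzene | C#Cc1ccc(OC)c(OC)c1 | starting material
5 | 4-[3-(3,4-dimethoxyphenyl)prop-2-ynoyl]-1,3-phenylene diacetate (ynone diacetate) | CC(=O)Oc1ccc(C(=O)C#Cc2ccc(OC)c(OC)c2)c(OC(C)=O)c1 | intermediate (not isolated)
6 | (E)-3-(diethylamino)-1-(2,4-dihydroxyphenyl)-3-(3,4-dimethoxyphenyl)prop-2-en-1-one (the alkene geometry has no bearing on the closure) | CCN(CC)/C(=C/C(=O)c1ccc(O)cc1O)c1ccc(OC)c(OC)c1 | intermediate (not isolated)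
7 | 2-(3,4-dimethoxyphenyl)-7-hydroxychromen-4-one | COc1ccc(-c2cc(=O)c3ccc(O)cc3o2)cc1OC | intermediate
8 | 2-(3,4-dimethoxyphenyl)-7-hydroxy-6,8-diiodochromen-4-one | COc1ccc(-c2cc(=O)c3cc(I)c(O)c(I)c3o2)cc1OC | intermediate
9 | prenylboronic acid pinacol ester | CC(C)=CCB1OC(C)(C)C(C)(C)O1 | starting material
10 | 2-(3,4-dimethoxyphenyl)-7-hydroxy-6,8-bis(3-methylbut-2-enyl)chromen-4-one | COc1ccc(-c2cc(=O)c3cc(CC=C(C)C)c(O)c(CC=C(C)C)c3o2)cc1OC | intermediate
11 | 7-{[diethoxy(methyl)silyl]oxy}-2-(3,4-dimethoxyphenyl)-6,8-bis(3-methylbut-2-enyl)chromen-4-one | COc1ccc(-c2cc(=O)c3cc(CC=C(C)C)c(O[Si](C)(OCC)OCC)c(CC=C(C)C)c3o2)cc1OC | intermediate (not isolated)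
12 | (2S)-4,7-bis{[diethoxy(methyl)silyl]oxy}-2-(3,4-dimethoxyphenyl)-6,8-bis(3-methylbut-2-enyl)-2H-chromene | COc1ccc([C@@H]2C=C(O[Si](C)(OCC)OCC)c3cc(CC=C(C)C)c(O[Si](C)(OCC)OCC)c(CC=C(C)C)c3O2)cc1OC | intermediate (not isolated)
13 | (2S)-2-(3,4-dimethoxyphenyl)-7-hydroxy-6,8-bis(3-methylbut-2-enyl)chroman-4-one | COc1ccc([C@@H]2CC(=O)c3cc(CC=C(C)C)c(O)c(CC=C(C)C)c3O2)cc1OC | target

## Step count and least certain steps

Total: 5 steps. Longest linear sequence: 5 steps (1 to 2 to 7 to 8 to 10 to 13); 3, 4 and 9 enter as purchased reagents.

**Step 2 (key step).**
- What may go wrong: coupling of the aryl palladium with the alkyne before carbon monoxide inserts; capture of the aroyl palladium by diethylamine in place of the alkyne; closure through the alpha carbon (5-exo) if the phenol is released before the amine has added to the ynone; slow oxidative addition if the acetates are lost too early and the arene becomes a phenoxide.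
- Fallback: a two-component ynone synthesis without carbon monoxide, setting out from 4 and rejoining the route at 7. 2,4-Dihydroxybenzoic acid F1 is acetylated (Ac2O, pyridine) to 2,4-diacetoxybenzoic acid F2, which oxalyl chloride and catalytic DMF convert into 2,4-diacetoxybenzoyl chloride F3. Acyl Sonogashira coupling of F3 with 4 (PdCl2(PPh3)2, CuI, Et3N, THF, rt) gives 5, now isolated, and stirring 5 in Et2NH at 40 to 60 °C unmasks the phenols and closes ring C to 7 as in step 2.

**Step 5.**
- What may go wrong: insufficient facial discrimination, because the C2 substituent is a conjugated aryl group and not the alkyl group of the best-behaved chromenone substrates; hydride delivery to the C4 carbonyl if the ketone is released in the flask before the copper hydride is quenched; ring opening by beta-elimination of the copper enolate before it is silylated; sluggish addition to an electron-rich vinylogous ester.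
- Fallback: racemic reduction followed by kinetic resolution, setting out from 10 and rejoining at 13. An achiral copper hydride (Cu(OAc)2, 1,2-bis(diphenylphosphino)benzene, (EtO)2MeSiH, THF; then aq. NH4F) should give racemic 2-(3,4-dimethoxyphenyl)-7-hydroxy-6,8-bis(3-methylbut-2-enyl)chroman-4-one F4. Asymmetric transfer hydrogenation with RuCl(p-cymene)[(R,R)-TsDPEN] in HCO2H–Et3N at rt, stopped near half conversion, is expected to reduce the (2R) ketone to the cis alcohol (2R,4R)-2-(3,4-dimethoxyphenyl)-6,8-bis(3-methylbut-2-enyl)chromane-4,7-diol F5 and leave 13, which is separated by chromatography. The prenyl alkenes are inert to this catalyst and the medium is not basic.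

**Step 4.**
- What may go wrong: bond formation at the tertiary allyl terminus at one or both sites; protodeiodination; a stalled second coupling at the more hindered C8, which lies between two oxygens.
- Fallback: allylation followed by cross-metathesis, which removes the regiochemical question because the allyl group is symmetrical; it sets out from 8 and rejoins at 10. Suzuki–Miyaura coupling of 8 with allylboronic acid pinacol ester (PdCl2(dppf), K2CO3, dioxane–H2O, 80 °C) should give 6,8-diallyl-2-(3,4-dimethoxyphenyl)-7-hydroxychromen-4-one F6. Double cross-metathesis of F6 with excess 2-methylbut-2-ene (second-generation Grubbs catalyst RuCl2(H2IMes)(PCy3)(=CHPh), CH2Cl2, 40 °C) then converts both allyl groups into prenyl groups and gives 10.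

**Step 3.**
- What may go wrong: a slow second iodination at C6 once C8 is substituted, or competing attack on ring B if the reaction has to be forced.
- Fallback: a route to the side chains without halogen, setting out from 7 and rejoining at 10. O-Allylation of 7 (allyl bromide, K2CO3, acetone, reflux) gives 7-(allyloxy)-2-(3,4-dimethoxyphenyl)chromen-4-one F7. Aromatic Claisen rearrangement (N,N-diethylaniline, 200 °C) moves the allyl group to C8, the position favoured in 7-allyloxychromenones, and gives 8-allyl-2-(3,4-dimethoxyphenyl)-7-hydroxychromen-4-one F8. A second O-allylation gives 8-allyl-7-(allyloxy)-2-(3,4-dimethoxyphenyl)chromen-4-one F9, and a second Claisen rearrangement, now possible only to C6, gives 6,8-diallyl-2-(3,4-dimethoxyphenyl)-7-hydroxychromen-4-one F6. Cross-metathesis of F6 with 2-methylbut-2-ene, as in the fallback for step 4, gives 10.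

## Further compounds

F1 | step 2 | 2,4-dihydroxybenzoic acid | O=C(O)c1ccc(O)cc1O
F2 | step 2 | 2,4-diacetoxybenzoic acid | CC(=O)Oc1ccc(C(=O)O)c(OC(C)=O)c1
F3 | step 2 | 2,4-diacetoxybenzoyl chloride | CC(=O)Oc1ccc(C(=O)Cl)c(OC(C)=O)c1
F4 | step 5 | racemic 2-(3,4-dimethoxyphenyl)-7-hydroxy-6,8-bis(3-methylbut-2-enyl)chroman-4-one | COc1ccc(C2CC(=O)c3cc(CC=C(C)C)c(O)c(CC=C(C)C)c3O2)cc1OC
F5 | step 5 | (2R,4R)-2-(3,4-dimethoxyphenyl)-6,8-bis(3-methylbut-2-enyl)chromane-4,7-diol | COc1ccc([C@H]2C[C@@H](O)c3cc(CC=C(C)C)c(O)c(CC=C(C)C)c3O2)cc1OC
F6 | step 4 | 6,8-diallyl-2-(3,4-dimethoxyphenyl)-7-hydroxychromen-4-one | COc1ccc(-c2cc(=O)c3cc(CC=C)c(O)c(CC=C)c3o2)cc1OC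
F7 | step 3 | 7-(allyloxy)-2-(3,4-dimethoxyphenyl)chromen-4-one | COc1ccc(-c2cc(=O)c3ccc(OCC=C)cc3o2)cc1OC
F8 | step 3 | 8-allyl-2-(3,4-dimethoxyphenyl)-7-hydroxychromen-4-one | COc1ccc(-c2cc(=O)c3ccc(O)c(CC=C)c3o2)cc1OC
F9 | step 3 | 8-allyl-7-(allyloxy)-2-(3,4-dimethoxyphenyl)chromen-4-one | COc1ccc(-c2cc(=O)c3ccc(OCC=C)c(CC=C)c3o2)cc1OC
A1 | alternative 1 | (5S)-5-(3,4-dimethoxyphenyl)-5-[(5-methylhex-4-en-1-yn-1-yl)oxy]pent-1-yn-3-one | C#CC(=O)C[C@H](OC#CCC=C(C)C)c1ccc(OC)c(OC)c1
A2 | alternative 1 | triisopropyl[(5-methylhex-4-en-1-yn-1-yl)oxy]silane | CC(C)=CCC#CO[Si](C(C)C)(C(C)C)C(C)C
A3 | alternative 1 | (2S)-2-(3,4-dimethoxyphenyl)-6,8-bis(3-methylbut-2-enyl)-7-(triisopropylsilyloxy)chroman-4-one | COc1ccc([C@@H]2CC(=O)c3cc(CC=C(C)C)c(O[Si](C(C)C)(C(C)C)C(C)C)c(CC=C(C)C)c3O2)cc1OC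
A4 | alternative 2 | (3S)-3-[2-bromo-5-(triisopropylsilyloxy)phenoxy]-3-(3,4-dimethoxyphenyl)-N-methoxy-N-methylpropanamide | CON(C)C(=O)C[C@H](Oc1cc(O[Si](C(C)C)(C(C)C)C(C)C)ccc1Br)c1ccc(OC)c(OC)c1
A5 | alternative 2 | (2S)-2-(3,4-dimethoxyphenyl)-7-(triisopropylsilyloxy)chroman-4-one | COc1ccc([C@@H]2CC(=O)c3ccc(O[Si](C(C)C)(C(C)C)C(C)C)cc3O2)cc1OC
A6 | alternative 3 | (E)-3-(3,4-dimethoxyphenyl)prop-2-enoic acid | COc1ccc(/C=C/C(=O)O)cc1OC
A7 | alternative 3 | malonic acid | OC(=O)CC(=O)O
A8 | alternative 3 | (2S)-2-(3,4-dimethoxyphenyl)-7-hydroxychroman-4-one | COc1ccc([C@@H]2CC(=O)c3ccc(O)cc3O2)cc1OC
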